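Its constants stand for no real mixture; the result is computed.

The south-west flask is the closed one, with everything in at once, so I started there.

| flask | substrate | reagent | time | remark |
|---|---|---|---|---|
| north-west | 10 mM (fed, over 1.50 min) | 20.0 mM | 1.5 min | a stirred flask in which substrate is dosed at a steady rate over 1.50 min without added volume, worked up at 1.5 min |
| south-west | 10 mM | 20.0 mM | 1.5 min | a closed flask charged with all of it at once and left for 1.5 min |
| south | 10 mM | 20.0 mM (fed, over 1.50 min) | 1.5 min | all but reagent at the start; reagent goes in evenly over 1.50 min, the run ends at 1.5 min |
| south-east | 10 mM | 20.0 mM |  | one stirred flow tank at steady state, fed with the mixture as stated, mean residence time 1.5 min |

- the set-up with the highest share of first product in all that became first product or double product or tris adduct, at the outlet or at the end ("none" if the first two lie within 2 percentage points) (north-west / south-west / south / south-east / none)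
- share of first product in all that became first product or double product or tris adduct, at the outlet or at the end, north-west
- share of first product in all that became first product or double product or tris adduct, at the outlet or at the end, south-west
- share of first product in all that became first product or double product or tris adduct, at the outlet or at the end, south
- share of first product in all that became first product or double product or tris adduct, at the outlet or at the end, south-east

- the stated concentrations are those of everything mixed, before any reaction; amounts are the same in each set-up
- the feed brings no volume worth counting
- run time (north-west): 1.5 min

    substrate + reagent → first product (k1 = 28 M⁻¹ s⁻¹)
    reagent + first product → double product (k2 = 6.5 M⁻¹ s⁻¹)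
    reagent + double product ⇌ tris adduct (K3 = 47 M⁻¹, k3 = 38 M⁻¹ s⁻¹)

Reagent turns substrate into first product, then first product into double product, and double product binds more reagent reversibly to give tris adduct. Let s be the fraction of substrate left, and m the first product as a fraction of the substrate charged.

My first guess for south-west was grim. At the charged reagent of south-west, first product has a half-life by step 2 alone of 0.089 min, short against the run of 1.5 min, which makes 16.9 half-lives and a mere trace. But reagent falls as it works, so that clock slows.

Better to drop the clock. Both steps use the same reagent, so dividing one rate by the other removes reagent and time, leaving κ = 0.232, the second rate constant over the first, the selectivity factor. In a stirred flask holding all its substrate from the start, m = (s^κ − s)/(1 − κ), with a top of 64.3%.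

That curve gives no s, though. With 2.00 equivalents, free reagent plus tris adduct late in south-west must equal first product, so the reciprocal of m grows steadily, and I got m = 13.5%. Then came the objection: tris adduct holds reagent back. The half-life of double product by step 3, forward rate alone and at the charged reagent, is 0.91 s, short against the run, so I took step 3 as equilibrated, which divides free reagent by 1.47 if the whole charge counts as double product, a generous count. That gave 18.1%, and the curve read backwards left s = 0.0202%, so the share equals m.

South rides the same curve. I expected it to stop higher up, but could not reckon its s by hand. The curve does not cover north-west or south-east, so I had no figure for them.

The forecast gave 26% for north-west, 18% for south-west, 45% for south and 31% for south-east, and concluded “Reagent dosing wins.”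

The simulation gave 26.5%, 18.0%, 44.8% and 31.1% in that order, with south best.

South led south-west by 27 percentage points, and striking out the reverse step, tris adduct back to reagent and double product, cuts that lead to 9.9 points, so this step is a part of the lead. South ended with 1.1% of its substrate left, against 0.020% in south-west, and the curve at that s gives 44.3%, where south held 44.3%. The south-west flask stopped at 50 s had 0.13% of its substrate left; the curve gives 27.4%, and that flask held 27.4%.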